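Everything rests on carrying ten of the twenty-one hydroxyls as formyl groups. The target allows this because seven ether carbons (C1 of ring A, C4 of rings B and D, C2 of rings C and E, C1 and C6 of ring G) lie ortho or para to carbons that end as C–OH. A CHO there first activates a C–F bond for aryl ether formation and is then exchanged for oxygen. The precursor is the complete A–H octaaryl heptaether bearing ten CHO and eleven OMe groups. One peracid treatment followed by methanolysis converts all ten C–CHO units into C–OH. Dimethyl acetals keep individual rings switched off until their fluoride is needed.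

Key step: step 29

Remark on numbering: rings are lettered A–H from the 2,4,6-trihydroxyphenyl end. C1 of each ring carries the oxygen that points toward ring A (in ring A, its only ether oxygen). The second ether carbon is C4 in B and D, C2 in C and E, C5 in F and C6 in G.

Remark on the order of couplings: a 2-aryloxybenzene-1,3-dicarbaldehyde unit can itself exchange its aryloxide. The weakly activated fluorides of rings C, E and G are therefore displaced first, on small fragments and with heat. The doubly activated fluorides of rings A, B and D are displaced last, near room temperature.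

Remark on free phenols: a free phenol is never left on a ring whose fluoride is to be displaced, because its phenoxide would deactivate that ring and start oligomerisation.

Assumption: compounds 1, 8, 17, 26, 30 and 36 are taken as catalogue chemicals.

Step 1
Reactants: 1 2-fluoro-5-methoxybenzaldehyde
Product: 2 2-(dimethoxymethyl)-1-fluoro-4-methoxybenzene
Conditions: HC(OMe)3, p-TsOH (cat.), MeOH, reflux; Et3N
Reagents that add atoms: trimethyl orthoformate COC(OC)OC
Why: Acid-catalysed acetalisation, pulled to completion by the orthoformate, hides the aldehyde from the organolithium base of the next step.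

Step 2
Reactants: 2 2-(dimethoxymethyl)-1-fluoro-4-methoxybenzene
Product: 5 2-fluoro-5-methoxybenzene-1,3-dicarbaldehyde (ring A fluoride), via aryllithium 3 (not isolated), via acetal aldehyde 4 (not isolated)
Conditions: s-BuLi, PMDTA, THF, −78 °C; DMF, −78 → 0 °C; 2 M HCl, rt
Reagents that add atoms: N,N-dimethylformamide CN(C)C=O; water O
Why: Directed ortho-metalation and formylation: with the lithium ion wrapped by the triamine the base follows acidity alone and takes the proton next to fluorine, and the acidic quench hydrolyses the acetal to the symmetrical dialdehyde.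

Step 3
Reactants: 5 2-fluoro-5-methoxybenzene-1,3-dicarbaldehyde
Product: 6 2-fluoro-5-hydroxybenzene-1,3-dicarbaldehyde
Conditions: BBr3, CH2Cl2, −78 → 0 °C; H2O
Reagents that add atoms: none
Why: Lewis-acid cleavage of an aryl methyl ether; the methoxy group is meta to both formyl groups and should behave as an ordinary anisole, while boron adducts of the aldehydes revert on aqueous work-up.

Step 4
Reactants: 6 2-fluoro-5-hydroxybenzene-1,3-dicarbaldehyde
Product: 7 4-fluoro-3,5-bis(dimethoxymethyl)phenol (masked monomer for rings B and D)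
Conditions: HC(OMe)3, p-TsOH (cat.), MeOH, rt; Et3N
Reagents that add atoms: trimethyl orthoformate COC(OC)OC
Why: Twofold acetalisation removes the activation of the C–F bond, so this phenol can act as a nucleophile without attacking itself or its own coupling products.

Step 5
Reactants: 8 4-fluoro-1,2-dimethoxybenzene
Product: 10 6-fluoro-2,3-dimethoxybenzaldehyde, via aryllithium 9 (not isolated)
Conditions: n-BuLi, THF, −78 °C; DMF; 2 M HCl
Reagents that add atoms: N,N-dimethylformamide CN(C)C=O
Why: Directed ortho-metalation at the carbon flanked by fluorine and methoxy, the most acidic site of the ring, followed by formylation.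

Step 6
Reactants: 10 6-fluoro-2,3-dimethoxybenzaldehyde
Product: 11 2-(dimethoxymethyl)-1-fluoro-3,4-dimethoxybenzene
Conditions: HC(OMe)3, p-TsOH (cat.), MeOH, reflux; Et3N
Reagents that add atoms: trimethyl orthoformate COC(OC)OC
Why: Acetalisation protects the aldehyde against both the alkyllithium and the peroxide of the next step.

Step 7
Reactants: 11 2-(dimethoxymethyl)-1-fluoro-3,4-dimethoxybenzene
Product: 15 2-fluoro-3-hydroxy-5,6-dimethoxybenzaldehyde, via aryllithium 12 (not isolated), via boronate 13 (not isolated), via phenol acetal 14 (not isolated)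
Conditions: s-BuLi, PMDTA, THF, −78 °C; B(OMe)3; H2O2, NaOH, 0 °C; Na2SO3; 2 M HCl, rt
Reagents that add atoms: hydrogen peroxide OO; water O
Why: Directed ortho-metalation next to fluorine (acidity control as in step 2), borylation and peroxide oxidation of the C–B bond; the acetal is opened only after the peroxide has been destroyed, so no Dakin-type loss of the formyl group can occur.

Step 8
Reactants: 15 2-fluoro-3-hydroxy-5,6-dimethoxybenzaldehyde
Product: 16 3-(allyloxy)-2-fluoro-5,6-dimethoxybenzaldehyde (ring C monomer)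
Conditions: allyl bromide, K2CO3, DMF, rt
Reagents that add atoms: allyl bromide C=CCBr
Why: Williamson etherification; the allyl group blocks the phenol, which as phenoxide would deactivate the neighbouring fluoride, and it can later be removed without acid.

Step 9
Reactants: 17 4-bromo-2,6-dimethoxybenzaldehyde
Product: 18 5-bromo-2-(dimethoxymethyl)-1,3-dimethoxybenzene
Conditions: HC(OMe)3, p-TsOH (cat.), MeOH, rt; Et3N
Reagents that add atoms: trimethyl orthoformate COC(OC)OC
Why: Acetalisation protects the aldehyde for the two organolithium steps that follow.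

Step 10
Reactants: 18 5-bromo-2-(dimethoxymethyl)-1,3-dimethoxybenzene
Product: 20 2-(dimethoxymethyl)-5-fluoro-1,3-dimethoxybenzene, via aryllithium 19 (not isolated)
Conditions: n-BuLi, THF, −78 °C; NFSI, −78 °C → rt; H2O
Reagents that add atoms: N-fluorobenzenesulfonimide O=S(=O)(c1ccccc1)N(F)S(=O)(=O)c1ccccc1
Why: Bromine–lithium exchange fixes the metal para to the acetal carbon and electrophilic fluorination places fluorine there; formylating a 5-fluororesorcinol diether would not give this pattern, because both deprotonation and electrophilic attack go next to fluorine.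

Step 11
Reactants: 20 2-(dimethoxymethyl)-5-fluoro-1,3-dimethoxybenzene
Product: 24 4-fluoro-3-hydroxy-2,6-dimethoxybenzaldehyde, via aryllithium 21 (not isolated), via boronate 22 (not isolated), via phenol acetal 23 (not isolated)
Conditions: s-BuLi, THF, −78 °C; B(OMe)3; H2O2, NaOH, 0 °C; Na2SO3; 1 M HCl, rt
Reagents that add atoms: hydrogen peroxide OO; water O
Why: The two ring protons are equivalent and each lies between fluorine and methoxy, so directed ortho-metalation, borylation and oxidation can give only one phenol.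

Step 12
Reactants: 24 4-fluoro-3-hydroxy-2,6-dimethoxybenzaldehyde
Product: 25 4-fluoro-2,6-dimethoxy-3-(methoxymethoxy)benzaldehyde (ring E monomer)
Conditions: MOMCl, i-Pr2NEt, CH2Cl2, 0 °C → rt
Reagents that add atoms: chloromethyl methyl ether COCCl
Why: O-alkylation to the methoxymethyl ether gives a base-stable phenol mask that is later removed by acid alone, orthogonal to the allyl group on ring F.

Step 13
Reactants: 26 3-hydroxy-4,5-dimethoxybenzaldehyde
Product: 27 3-(allyloxy)-4,5-dimethoxybenzaldehyde
Conditions: allyl bromide, K2CO3, DMF, rt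
Reagents that add atoms: allyl bromide C=CCBr
Why: Williamson etherification marks the oxygen that will later bind ring G and so differentiates the two oxygens of ring F.

Step 14
Reactants: 27 3-(allyloxy)-4,5-dimethoxybenzaldehyde
Product: 29 3-(allyloxy)-4,5-dimethoxyphenol (ring F monomer), via aryl formate 28 (not isolated)
Conditions: H2O2 (30 %), H2SO4 (cat.), MeOH, rt
Reagents that add atoms: hydrogen peroxide OO
Why: Acid-catalysed Dakin-type (Baeyer–Villiger) oxidation: the para methoxy group secures aryl migration, the formate is methanolysed in the same pot, and the allyl double bond, which a peracid might epoxidise, is left alone.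

Step 15
Reactants: 30 5-bromo-2,3-difluorophenol
Product: 31 6-bromo-3,4-difluoro-2-hydroxybenzaldehyde
Conditions: MgCl2, Et3N, (CH2O)n, MeCN, reflux; 1 M HCl
Reagents that add atoms: formaldehyde (as paraformaldehyde) C=O
Why: Magnesium-mediated ortho-formylation of a phenol (Casnati–Skattebøl reaction): the magnesium phenoxide delivers formaldehyde only to an ortho carbon, and C6 is the only free one.

Step 16
Reactants: 31 6-bromo-3,4-difluoro-2-hydroxybenzaldehyde
Product: 32 6-bromo-3,4-difluoro-2-methoxybenzaldehyde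
Conditions: MeI (excess), K2CO3, DMF, rt
Reagents that add atoms: iodomethane CI
Why: Williamson methylation, which at room temperature should be much faster than attack of the weakly nucleophilic salicylaldehyde phenoxide on the para fluorine of the product.

Step 17
Reactants: 32 6-bromo-3,4-difluoro-2-methoxybenzaldehyde
Product: 33 1-bromo-2-(dimethoxymethyl)-4,5-difluoro-3-methoxybenzene
Conditions: HC(OMe)3, p-TsOH (cat.), MeOH, reflux; Et3N
Reagents that add atoms: trimethyl orthoformate COC(OC)OC
Why: Acetalisation protects this formyl group (C4 of ring G) for the metalation and switches off the activation of the fluorine reserved for ring F.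

Step 18
Reactants: 33 1-bromo-2-(dimethoxymethyl)-4,5-difluoro-3-methoxybenzene
Product: 35 2-(dimethoxymethyl)-4,5-difluoro-3-methoxybenzaldehyde (ring G monomer), via arylmagnesium chloride 34 (not isolated)
Conditions: i-PrMgCl·LiCl, THF, −15 °C; DMF, −15 °C → rt; pH 7 buffer
Reagents that add atoms: N,N-dimethylformamide CN(C)C=O
Why: Bromine–magnesium exchange and formylation; the arylmagnesium has no fluorine ortho to the metal, so aryne formation is excluded, and the neutral quench keeps the acetal.

Step 19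
Reactants: 35 2-(dimethoxymethyl)-4,5-difluoro-3-methoxybenzaldehyde; 36 3,4,5-trimethoxyphenol
Product: 38 5-fluoro-3-methoxy-4-(3,4,5-trimethoxyphenoxy)benzene-1,2-dicarbaldehyde (G–H fluoride), via G–H acetal 37 (not isolated)
Conditions: K2CO3, DMF, 70 °C; then 2 M HCl, THF, rt
Reagents that add atoms: water O
Why: SNAr in which only the fluorine para to the free formyl group can form a stabilised Meisenheimer adduct (the other is meta to it and para to a mere acetal carbon), so ring H enters at C6 next to the methoxy group, and acid then uncovers the second formyl group that switches on the fluorine at C1.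

Step 20
Reactants: 25 4-fluoro-2,6-dimethoxy-3-(methoxymethoxy)benzaldehyde; 29 3-(allyloxy)-4,5-dimethoxyphenol
Product: 39 4-[3-(allyloxy)-4,5-dimethoxyphenoxy]-2,6-dimethoxy-3-(methoxymethoxy)benzaldehyde (E–F dimer)
Conditions: Cs2CO3, DMSO, 100 °C
Reagents that add atoms: none
Why: SNAr of an unhindered, electron-rich phenoxide on a fluoride para to the formyl group; the heat needed for this weakly activated ring is harmless because neither monomer contains an exchange-prone aryl ether.

Step 21
Reactants: 39 E–F dimer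
Product: 40 4-(3-hydroxy-4,5-dimethoxyphenoxy)-2,6-dimethoxy-3-(methoxymethoxy)benzaldehyde
Conditions: Pd(PPh3)4 (cat.), K2CO3, MeOH, 50 °C; pH 7 buffer
Reagents that add atoms: none
Why: Palladium-catalysed allyl transfer (Tsuji–Trost type) from the aryl allyl ether to methanol frees the ring F phenol while the methoxymethyl ether and the aldehyde are untouched by base.

Step 22
Reactants: 40 E–F phenol; 38 G–H fluoride
Product: 41 MOM-protected E–F–G–H tetramer
Conditions: K2CO3, 4 Å sieves, DMF, 50 °C
Reagents that add atoms: none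
Why: SNAr at C1 of ring G, now para to one formyl group and meta to the other; moderate temperature and exclusion of water spare the base-sensitive ortho-dialdehyde.

Step 23
Reactants: 41 MOM-protected E–F–G–H tetramer
Product: 42 E–F–G–H phenol (free OH at C1 of ring E)
Conditions: 3 M HCl, THF, 45 °C
Reagents that add atoms: none
Why: Acid hydrolysis of the formaldehyde acetal; aldehydes, diaryl ethers and methyl ethers are inert to aqueous acid, which is why the acid-labile mask was put on the fragment that carries the ortho-dialdehyde.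

Step 24
Reactants: 16 3-(allyloxy)-2-fluoro-5,6-dimethoxybenzaldehyde; 7 4-fluoro-3,5-bis(dimethoxymethyl)phenol
Product: 43 3-(allyloxy)-2-[4-fluoro-3,5-bis(dimethoxymethyl)phenoxy]-5,6-dimethoxybenzaldehyde (C–D dimer with ring D masked)
Conditions: Cs2CO3, DMSO, 130 °C
Reagents that add atoms: none
Why: SNAr on a fluoride ortho to the formyl group; the acetal-masked phenoxide is a better nucleophile than its diformyl form, its own fluorine is inert, and the forcing conditions meet only robust monomers.

Step 25
Reactants: 43 C–D dimer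
Product: 44 2-[4-fluoro-3,5-bis(dimethoxymethyl)phenoxy]-3-hydroxy-5,6-dimethoxybenzaldehyde
Conditions: Pd(PPh3)4 (cat.), K2CO3, MeOH, 50 °C; pH 7 buffer
Reagents that add atoms: none
Why: Tsuji–Trost-type deallylation under basic conditions frees the ring C phenol and leaves the acid-labile ring D acetals closed.

Step 26
Reactants: 5 2-fluoro-5-methoxybenzene-1,3-dicarbaldehyde; 7 4-fluoro-3,5-bis(dimethoxymethyl)phenol
Product: 46 2-(4-fluoro-3,5-diformylphenoxy)-5-methoxybenzene-1,3-dicarbaldehyde (A–B fluoride), via A–B acetal 45 (not isolated)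
Conditions: K2CO3, DMF, rt; then 1 M HCl, THF, rt
Reagents that add atoms: water O
Why: SNAr on the fluoride flanked by two formyl groups stops cleanly at the dimer because the ring B fluorine is dormant during coupling, and acetal hydrolysis then arms it.

Step 27
Reactants: 46 A–B fluoride; 44 C–D phenol
Product: 48 A–B–C–D heptaaldehyde fluoride, via A–D acetal 47 (not isolated)
Conditions: K2CO3, DMF, 0 °C → rt; then 1 M HCl, THF, rt
Reagents that add atoms: water O
Why: SNAr at C4 of ring B, where fluoride leaves far faster than the aryloxide on the equally activated C1 of ring A; ring D stays dormant until the acid treatment uncovers its two formyl groups.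

Step 28
Reactants: 48 A–B–C–D heptaaldehyde fluoride; 42 E–F–G–H phenol
Product: 49 decaformyl undeca-O-methyl octamer
Conditions: K2CO3, DMF, rt → 40 °C
Reagents that add atoms: none
Why: SNAr at C4 of ring D, made strongly electrophilic by two ortho formyl groups and bearing the only fluoride left, so the fourfold ortho-substituted D–O–E ether should form near room temperature before aryloxide exchange at rings A and B sets in.

Step 29
Reactants: 49 decaformyl undeca-O-methyl octamer
Product: 51 decahydroxy undeca-O-methyl octamer, via decaformate 50 (not isolated)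
Conditions: mCPBA (excess), CH2Cl2, 0 → 40 °C; aq. Na2SO3 wash; then degassed MeOH, HCl (cat.), rt, argon
Reagents that add atoms: 3-chloroperbenzoic acid O=C(OO)c1cccc(Cl)c1
Why: Every formyl group takes up the peracid to give a Criegee adduct whose O–O bond breaks as the ring carbon shifts from carbon to oxygen; the aryl formates resist further oxidation and are opened by methanol only after the oxidant is gone, which protects the emerging catechol and pyrogallol units from quinone formation. The reaction type is the Baeyer–Villiger (Dakin-type) oxidation of ortho- or para-alkoxybenzaldehydes, which is also known for dialkoxy benzenedicarbaldehydes. No ring is closed and no stereocentre is made. The selectivity needed is aryl over hydride migration at all ten sites, and each migrating carbon has an oxygen substituent ortho or para to it: C1–O in ring A, C4–O in rings B and D, C2–O and C4–OMe in ring C, both flanking OMe groups and C2–O in ring E, C6–O for C3 and C5–OMe plus C1–O for C4 in ring G. On the diformyl rings the first oxidation replaces an acceptor by a formyloxy donor, so the second should be easier than the first. Rings F and H carry no formyl group and should survive as long as the temperature stays at or below 40 °C.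

Step 30
Reactants: 51 decahydroxy undeca-O-methyl octamer
Product: 52 CNP0309601.0 (target)
Conditions: BBr3 (excess), CH2Cl2, −78 °C → rt; H2O, argon
Reagents that add atoms: none
Why: Lewis-acid cleavage of all eleven aryl methyl ethers; diaryl ether bonds are inert to BBr3 and the free phenols are only converted into borates that hydrolyse on work-up.

Compound list
1 | 2-fluoro-5-methoxybenzaldehyde | COc1ccc(F)c(C=O)c1 | starting material
2 | 2-(dimethoxymethyl)-1-fluoro-4-methoxybenzene | COc1ccc(F)c(C(OC)OC)c1 | intermediate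
3 | [3-(dimethoxymethyl)-2-fluoro-5-methoxyphenyl]lithium | COc1cc([Li])c(F)c(C(OC)OC)c1 | intermediate
4 | 3-(dimethoxymethyl)-2-fluoro-5-methoxybenzaldehyde | COc1cc(C=O)c(F)c(C(OC)OC)c1 | intermediate
5 | 2-fluoro-5-methoxybenzene-1,3-dicarbaldehyde | COc1cc(C=O)c(F)c(C=O)c1 | intermediate
6 | 2-fluoro-5-hydroxybenzene-1,3-dicarbaldehyde | Oc1cc(C=O)c(F)c(C=O)c1 | intermediate
7 | 4-fluoro-3,5-bis(dimethoxymethyl)phenol | COC(OC)c1cc(O)cc(C(OC)OC)c1F | intermediate
8 | 4-fluoro-1,2-dimethoxybenzene | COc1ccc(F)cc1OC | starting material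
9 | (6-fluoro-2,3-dimethoxyphenyl)lithium | COc1ccc(F)c([Li])c1OC | intermediate
10 | 6-fluoro-2,3-dimethoxybenzaldehyde | COc1ccc(F)c(C=O)c1OC | intermediate
11 | 2-(dimethoxymethyl)-1-fluoro-3,4-dimethoxybenzene | COc1ccc(F)c(C(OC)OC)c1OC | intermediate
12 | [3-(dimethoxymethyl)-2-fluoro-4,5-dimethoxyphenyl]lithium | COc1cc([Li])c(F)c(C(OC)OC)c1OC | intermediate
13 | dimethyl [3-(dimethoxymethyl)-2-fluoro-4,5-dimethoxyphenyl]boronate | COc1cc(B(OC)OC)c(F)c(C(OC)OC)c1OC | intermediate
14 | 3-(dimethoxymethyl)-2-fluoro-4,5-dimethoxyphenol | COc1cc(O)c(F)c(C(OC)OC)c1OC | intermediate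
15 | 2-fluoro-3-hydroxy-5,6-dimethoxybenzaldehyde | COc1cc(O)c(F)c(C=O)c1OC | intermediate
16 | 3-(allyloxy)-2-fluoro-5,6-dimethoxybenzaldehyde | C=CCOc1cc(OC)c(OC)c(C=O)c1F | intermediate
17 | 4-bromo-2,6-dimethoxybenzaldehyde | COc1cc(Br)cc(OC)c1C=O | starting material
18 | 5-bromo-2-(dimethoxymethyl)-1,3-dimethoxybenzene | COc1cc(Br)cc(OC)c1C(OC)OC | intermediate
19 | [4-(dimethoxymethyl)-3,5-dimethoxyphenyl]lithium | COc1cc([Li])cc(OC)c1C(OC)OC | intermediate
20 | 2-(dimethoxymethyl)-5-fluoro-1,3-dimethoxybenzene | COc1cc(F)cc(OC)c1C(OC)OC | intermediate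
21 | [3-(dimethoxymethyl)-6-fluoro-2,4-dimethoxyphenyl]lithium | COc1cc(F)c([Li])c(OC)c1C(OC)OC | intermediate
22 | dimethyl [3-(dimethoxymethyl)-6-fluoro-2,4-dimethoxyphenyl]boronate | COc1cc(F)c(B(OC)OC)c(OC)c1C(OC)OC | intermediate
23 | 3-(dimethoxymethyl)-6-fluoro-2,4-dimethoxyphenol | COc1cc(F)c(O)c(OC)c1C(OC)OC | intermediate
24 | 4-fluoro-3-hydroxy-2,6-dimethoxybenzaldehyde | COc1cc(F)c(O)c(OC)c1C=O | intermediate
25 | 4-fluoro-2,6-dimethoxy-3-(methoxymethoxy)benzaldehyde | COCOc1c(F)cc(OC)c(C=O)c1OC | intermediate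
26 | 3-hydroxy-4,5-dimethoxybenzaldehyde | COc1cc(C=O)cc(O)c1OC | starting material
27 | 3-(allyloxy)-4,5-dimethoxybenzaldehyde | C=CCOc1cc(C=O)cc(OC)c1OC | intermediate
28 | 3-(allyloxy)-4,5-dimethoxyphenyl formate | C=CCOc1cc(OC=O)cc(OC)c1OC | intermediate
29 | 3-(allyloxy)-4,5-dimethoxyphenol | C=CCOc1cc(O)cc(OC)c1OC | intermediate
30 | 5-bromo-2,3-difluorophenol | Oc1cc(Br)cc(F)c1F | starting material
31 | 6-bromo-3,4-difluoro-2-hydroxybenzaldehyde | Oc1c(C=O)c(Br)cc(F)c1F | intermediate
32 | 6-bromo-3,4-difluoro-2-methoxybenzaldehyde | COc1c(C=O)c(Br)cc(F)c1F | intermediate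
33 | 1-bromo-2-(dimethoxymethyl)-4,5-difluoro-3-methoxybenzene | COc1c(C(OC)OC)c(Br)cc(F)c1F | intermediate
34 | [2-(dimethoxymethyl)-4,5-difluoro-3-methoxyphenyl]magnesium chloride | COc1c(C(OC)OC)c([Mg]Cl)cc(F)c1F | intermediate
35 | 2-(dimethoxymethyl)-4,5-difluoro-3-methoxybenzaldehyde | COc1c(C(OC)OC)c(C=O)cc(F)c1F | intermediate
36 | 3,4,5-trimethoxyphenol | COc1cc(O)cc(OC)c1OC | starting material
37 | 2-(dimethoxymethyl)-5-fluoro-3-methoxy-4-(3,4,5-trimethoxyphenoxy)benzaldehyde | COc1c(C(OC)OC)c(C=O)cc(F)c1Oc1cc(OC)c(OC)c(OC)c1 | intermediate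
38 | 5-fluoro-3-methoxy-4-(3,4,5-trimethoxyphenoxy)benzene-1,2-dicarbaldehyde | COc1c(C=O)c(C=O)cc(F)c1Oc1cc(OC)c(OC)c(OC)c1 | intermediate
39 | 4-[3-(allyloxy)-4,5-dimethoxyphenoxy]-2,6-dimethoxy-3-(methoxymethoxy)benzaldehyde | COCOc1c(Oc2cc(OC)c(OC)c(OCC=C)c2)cc(OC)c(C=O)c1OC | intermediate
40 | 4-(3-hydroxy-4,5-dimethoxyphenoxy)-2,6-dimethoxy-3-(methoxymethoxy)benzaldehyde | COCOc1c(Oc2cc(OC)c(OC)c(O)c2)cc(OC)c(C=O)c1OC | intermediate
41 | E–F–G–H tetramer with OMOM at C1 of ring E (E: 4,6-di-OMe, 5-CHO; F: 3,4-di-OMe; G: 3,4-di-CHO, 5-OMe; H: 3,4,5-tri-OMe) | COCOc1c(Oc2cc(OC)c(OC)c(Oc3cc(C=O)c(C=O)c(OC)c3Oc3cc(OC)c(OC)c(OC)c3)c2)cc(OC)c(C=O)c1OC | intermediate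
42 | E–F–G–H tetramer with free OH at C1 of ring E | Oc1c(Oc2cc(OC)c(OC)c(Oc3cc(C=O)c(C=O)c(OC)c3Oc3cc(OC)c(OC)c(OC)c3)c2)cc(OC)c(C=O)c1OC | intermediate
43 | 3-(allyloxy)-2-[4-fluoro-3,5-bis(dimethoxymethyl)phenoxy]-5,6-dimethoxybenzaldehyde | C=CCOc1cc(OC)c(OC)c(C=O)c1Oc1cc(C(OC)OC)c(F)c(C(OC)OC)c1 | intermediate
44 | 2-[4-fluoro-3,5-bis(dimethoxymethyl)phenoxy]-3-hydroxy-5,6-dimethoxybenzaldehyde | Oc1cc(OC)c(OC)c(C=O)c1Oc1cc(C(OC)OC)c(F)c(C(OC)OC)c1 | intermediate
45 | 2-[4-fluoro-3,5-bis(dimethoxymethyl)phenoxy]-5-methoxybenzene-1,3-dicarbaldehyde | COc1cc(C=O)c(Oc2cc(C(OC)OC)c(F)c(C(OC)OC)c2)c(C=O)c1 | intermediate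
46 | 2-(4-fluoro-3,5-diformylphenoxy)-5-methoxybenzene-1,3-dicarbaldehyde | COc1cc(C=O)c(Oc2cc(C=O)c(F)c(C=O)c2)c(C=O)c1 | intermediate
47 | A–B–C–D tetramer fluoride, five CHO on rings A–C, ring D as bis(dimethyl acetal) | COc1cc(C=O)c(Oc2cc(C=O)c(Oc3cc(OC)c(OC)c(C=O)c3Oc3cc(C(OC)OC)c(F)c(C(OC)OC)c3)c(C=O)c2)c(C=O)c1 | intermediate
48 | A–B–C–D tetramer fluoride, heptaaldehyde (F at C4 of ring D) | COc1cc(C=O)c(Oc2cc(C=O)c(Oc3cc(OC)c(OC)c(C=O)c3Oc3cc(C=O)c(F)c(C=O)c3)c(C=O)c2)c(C=O)c1 | intermediate
49 | decaformyl undeca-O-methyl octamer | COc1cc(C=O)c(Oc2cc(C=O)c(Oc3cc(OC)c(OC)c(C=O)c3Oc3cc(C=O)c(Oc4c(Oc5cc(OC)c(OC)c(Oc6cc(C=O)c(C=O)c(OC)c6Oc6cc(OC)c(OC)c(OC)c6)c5)cc(OC)c(C=O)c4OC)c(C=O)c3)c(C=O)c2)c(C=O)c1 | intermediate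
50 | deca(formyloxy) undeca-O-methyl octamer | COc1cc(OC=O)c(Oc2cc(OC=O)c(Oc3cc(OC)c(OC)c(OC=O)c3Oc3cc(OC=O)c(Oc4c(Oc5cc(OC)c(OC)c(Oc6cc(OC=O)c(OC=O)c(OC)c6Oc6cc(OC)c(OC)c(OC)c6)c5)cc(OC)c(OC=O)c4OC)c(OC=O)c3)c(OC=O)c2)c(OC=O)c1 | intermediate
51 | decahydroxy undeca-O-methyl octamer | COc1cc(O)c(Oc2cc(O)c(Oc3cc(OC)c(OC)c(O)c3Oc3cc(O)c(Oc4c(Oc5cc(OC)c(OC)c(Oc6cc(O)c(O)c(OC)c6Oc6cc(OC)c(OC)c(OC)c6)c5)cc(OC)c(O)c4OC)c(O)c3)c(O)c2)c(O)c1 | intermediate
52 | CNP0309601.0 | Oc1cc(O)c(Oc2cc(O)c(Oc3cc(O)c(O)c(O)c3Oc3cc(O)c(Oc4c(Oc5cc(O)c(O)c(Oc6cc(O)c(O)c(O)c6Oc6cc(O)c(O)c(O)c6)c5)cc(O)c(O)c4O)c(O)c3)c(O)c2)c(O)c1 | target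

Total step count: 30.
Longest linear sequence: 11 steps (9, 10, 11, 12, 20, 21, 22, 23, 28, 29, 30).

Steps most likely to fail

Step 29.
- What may go wrong: hydride instead of aryl migration in the Criegee adducts of the electron-poor diformyl rings A, B and D, or stalling at partly oxidised stages. Over ten sites either process multiplies into a mixture that cannot be separated.
- Idea of the fallback: the oxidation is divided over two smaller substrates, and formyl groups are removed as soon as they have done their activating work.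
- Start and return: it sets out from 47 (isolated instead of being hydrolysed) and from 42, and comes back to the route at 52.
- Left half: mCPBA buffered with NaHCO3 in CH2Cl2 should oxidise the five free formyl groups of rings A, B and C to the tetramer pentaformate F1 while the ring D acetals stay closed. K2CO3 in degassed MeOH gives the tetramer pentaphenol F2. MeI and K2CO3 in DMF give the penta-O-methyl ether F3. 1 M HCl in THF gives the ring D dialdehyde fluoride F4.
- Coupling and finish: SNAr of F4 with 42 (K2CO3, DMF) gives the pentaformyl octamer F5, which no longer holds exchange-prone ether carbons in rings A and B. A second, fivefold Baeyer–Villiger oxidation leads through the octamer pentaformate F6 to the octamer pentaphenol F7. BBr3 then cleaves the sixteen methyl ethers of F7 to 52.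

Step 28.
- What may go wrong: slow attack of the doubly ortho-substituted ring E phenoxide at the ring D fluoride, so that aryloxide exchange at C1 of ring A and C4 of ring B overtakes it and scrambles the chain.
- Idea of the fallback: the hindered bond is made on a partner without competing sites, and the last bond becomes the less hindered B–O–C ether.
- Start and return: it sets out from 43 and 42 and comes back at 49.
- Sequence: 1 M HCl in THF opens the acetals of 43 to the O-allyl C–D trialdehyde fluoride F8. F8 can be heated with 42 (K2CO3, DMF) because neither partner contains another doubly activated ether carbon, and this gives the O-allyl hexamer F9. Pd(PPh3)4 and p-toluenesulfinic acid in CH2Cl2 remove the allyl group under neutral conditions that spare the ortho-dialdehyde, giving the hexamer phenol F10. SNAr of F10, whose phenoxide has only one ortho substituent, on 46 (K2CO3, DMF, 0 °C → rt) gives 49.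

Step 24.
- What may go wrong: the Meisenheimer adduct fails to form. The ring C fluoride has one ortho formyl acceptor but a para methoxy donor and two ortho neighbours, so decay of the aldehyde at the temperature required may outrun substitution.
- Idea of the fallback: copper-catalysed Ullmann ether synthesis, which does not depend on stabilising an anionic adduct.
- Start and return: it sets out from 7 and comes back at 43.
- Sequence: commercial 3,4-dimethoxyphenol F11 is brominated with NBS in MeCN, para to a methoxy group and ortho to the hydroxyl, to give 2-bromo-4,5-dimethoxyphenol F12. Allyl bromide and K2CO3 give 1-(allyloxy)-2-bromo-4,5-dimethoxybenzene F13. LDA in THF at −78 °C removes the proton between bromine and methoxy, and DMF gives 3-(allyloxy)-2-bromo-5,6-dimethoxybenzaldehyde F14. Coupling of F14 with 7 (CuI, picolinic acid, K3PO4, DMSO, 90 °C) gives 43, the dormant fluorine of 7 being inert to copper catalysis.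

Further compounds
F1 | step 29 | A–B–C–D tetramer fluoride, rings A–C as pentaformate, ring D as bis(dimethyl acetal) | COc1cc(OC=O)c(Oc2cc(OC=O)c(Oc3cc(OC)c(OC)c(OC=O)c3Oc3cc(C(OC)OC)c(F)c(C(OC)OC)c3)c(OC=O)c2)c(OC=O)c1
F2 | step 29 | A–B–C–D tetramer fluoride, pentaphenol, ring D as bis(dimethyl acetal) | COc1cc(O)c(Oc2cc(O)c(Oc3cc(OC)c(OC)c(O)c3Oc3cc(C(OC)OC)c(F)c(C(OC)OC)c3)c(O)c2)c(O)c1
F3 | step 29 | A–B–C–D tetramer fluoride, octa-O-methyl, ring D as bis(dimethyl acetal) | COc1cc(OC)c(Oc2cc(OC)c(Oc3cc(OC)c(OC)c(OC)c3Oc3cc(C(OC)OC)c(F)c(C(OC)OC)c3)c(OC)c2)c(OC)c1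
F4 | step 29 | A–B–C–D tetramer fluoride, octa-O-methyl, ring D dialdehyde | COc1cc(OC)c(Oc2cc(OC)c(Oc3cc(OC)c(OC)c(OC)c3Oc3cc(C=O)c(F)c(C=O)c3)c(OC)c2)c(OC)c1
F5 | step 29 | pentaformyl hexadeca-O-methyl octamer | COc1cc(OC)c(Oc2cc(OC)c(Oc3cc(OC)c(OC)c(OC)c3Oc3cc(C=O)c(Oc4c(Oc5cc(OC)c(OC)c(Oc6cc(C=O)c(C=O)c(OC)c6Oc6cc(OC)c(OC)c(OC)c6)c5)cc(OC)c(C=O)c4OC)c(C=O)c3)c(OC)c2)c(OC)c1
F6 | step 29 | penta(formyloxy) hexadeca-O-methyl octamer | COc1cc(OC)c(Oc2cc(OC)c(Oc3cc(OC)c(OC)c(OC)c3Oc3cc(OC=O)c(Oc4c(Oc5cc(OC)c(OC)c(Oc6cc(OC=O)c(OC=O)c(OC)c6Oc6cc(OC)c(OC)c(OC)c6)c5)cc(OC)c(OC=O)c4OC)c(OC=O)c3)c(OC)c2)c(OC)c1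
F7 | step 29 | pentahydroxy hexadeca-O-methyl octamer | COc1cc(OC)c(Oc2cc(OC)c(Oc3cc(OC)c(OC)c(OC)c3Oc3cc(O)c(Oc4c(Oc5cc(OC)c(OC)c(Oc6cc(O)c(O)c(OC)c6Oc6cc(OC)c(OC)c(OC)c6)c5)cc(OC)c(O)c4OC)c(O)c3)c(OC)c2)c(OC)c1
F8 | step 28 | 3-(allyloxy)-2-(4-fluoro-3,5-diformylphenoxy)-5,6-dimethoxybenzaldehyde | C=CCOc1cc(OC)c(OC)c(C=O)c1Oc1cc(C=O)c(F)c(C=O)c1
F9 | step 28 | C–D–E–F–G–H hexamer hexaaldehyde with O-allyl at C1 of ring C | C=CCOc1cc(OC)c(OC)c(C=O)c1Oc1cc(C=O)c(Oc2c(Oc3cc(OC)c(OC)c(Oc4cc(C=O)c(C=O)c(OC)c4Oc4cc(OC)c(OC)c(OC)c4)c3)cc(OC)c(C=O)c2OC)c(C=O)c1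
F10 | step 28 | C–D–E–F–G–H hexamer hexaaldehyde with free OH at C1 of ring C | Oc1cc(OC)c(OC)c(C=O)c1Oc1cc(C=O)c(Oc2c(Oc3cc(OC)c(OC)c(Oc4cc(C=O)c(C=O)c(OC)c4Oc4cc(OC)c(OC)c(OC)c4)c3)cc(OC)c(C=O)c2OC)c(C=O)c1
F11 | step 24 | 3,4-dimethoxyphenol | COc1ccc(O)cc1OC
F12 | step 24 | 2-bromo-4,5-dimethoxyphenol | COc1cc(O)c(Br)cc1OC
F13 | step 24 | 1-(allyloxy)-2-bromo-4,5-dimethoxybenzene | C=CCOc1cc(OC)c(OC)cc1Br
F14 | step 24 | 3-(allyloxy)-2-bromo-5,6-dimethoxybenzaldehyde | C=CCOc1cc(OC)c(OC)c(C=O)c1Br
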